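**Plan**

- Retrosynthetic cuts: the three MOM ethers and the C3–OH of ring C (C–H oxygenation); ring C at O1–C2 (oxa-Michael) and at C4–C3 (acetylide plus aldehyde), which separates a ring-A salicylaldehyde from a ring-B aryl alkyne; the dimethylpyran at C3=C4 and at O–C8a (chromene numbering); the 1,1-dimethylallyl group back to an α-aryl isobutyrate.
- Forward order: ring B (from 5-bromo-2-fluorophenol) receives the quaternary side chain, Br on C1' and CHO on C2'; the pyran ring is annulated in one flask and dehydrated; C1' becomes an alkyne; the alkyne is added to the ring-A aldehyde; ring C is closed, C3 is hydroxylated and the phenols are freed.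
- Enabling feature: the pyran ring shares the C2'–C3' edge of ring B, so its C4 (on C2') and its oxygen (on C3') stand 1,3 to each other. A formyl carbon on C2' next to a C3'–F is therefore a 1,3-dielectrophile, which the C–C–O unit of strained 2,2-dimethyloxirane, opened reductively to a 1,3-dianion, bridges in a formal [3+3] annulation.
- Stereochemistry: the target has no stereocentre; the chromene C3=C4 bond is cis by ring constraint; the two carbinol centres formed on the way (steps 6 and 12) are racemic and are destroyed (steps 7 and 13).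

Key step: step 6

Remark: ring-B locants are 1' (carbon bound to C2 of ring C), 2' (carbon bearing the pyran CH=), 3' (carbon bearing the pyran oxygen), 4' (OH), 6' (1,1-dimethylallyl); in step 11 the hydroxyl left free is assumed to be the hindered, hydrogen-bonded one between CHO and prenyl.

**Route**

Step 1
Reactants: 1 5-bromo-2-fluorophenol
Product: 2 4-bromo-1-fluoro-2-(methoxymethoxy)benzene
Conditions: MOMCl, i-Pr2NEt, CH2Cl2, 0 °C to rt
Reagents that add atoms: chloromethyl methyl ether (MOMCl), COCCl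
Why: Williamson-type O-alkylation masks the future 4'-OH as a MOM acetal ether that should survive the later organolithium and alkoxide steps.

Step 2
Reactants: 2 4-bromo-1-fluoro-2-(methoxymethoxy)benzene
Product: 3 methyl 2-[4-fluoro-3-(methoxymethoxy)phenyl]-2-methylpropanoate
Conditions: methyl 2-methylpropanoate, LiN(C6H11)2, Pd(dba)2 (cat.), P(t-Bu)3 (cat.), toluene, rt
Reagents that add atoms: methyl 2-methylpropanoate, COC(=O)C(C)C
Why: palladium-catalysed α-arylation of the ester enolate, in which zerovalent palladium inserts into the C–Br bond and leaves the C–F bond alone, should set the quaternary benzylic carbon of the future 1,1-dimethylallyl group.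

Step 3
Reactants: 3 methyl 2-[4-fluoro-3-(methoxymethoxy)phenyl]-2-methylpropanoate
Product: 4 methyl 2-[2-bromo-4-fluoro-5-(methoxymethoxy)phenyl]-2-methylpropanoate
Conditions: NBS, MeCN, 0 °C to rt
Reagents that add atoms: N-bromosuccinimide, O=C1CCC(=O)N1Br
Why: electrophilic aromatic bromination should go para to the MOM ether, the only activated position not squeezed between two substituents, which places the handle for ring C on C1'.

Step 4
Reactants: 4 methyl 2-[2-bromo-4-fluoro-5-(methoxymethoxy)phenyl]-2-methylpropanoate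
Product: 6 1-bromo-5-fluoro-4-(methoxymethoxy)-2-(2-methylbut-3-en-2-yl)benzene, via aldehyde 5 (not isolated)
Conditions: i-Bu2AlH, toluene, −78 °C; then Ph3P=CH2 (from MePPh3Br, KOt-Bu), THF, −78 °C to rt
Reagents that add atoms: methyltriphenylphosphonium bromide, C[P+](c1ccccc1)(c1ccccc1)c1ccccc1.[Br-]
Why: partial hydride reduction of the hindered ester to the aluminium hemiacetal and Wittig methylenation of the aldehyde released in the flask should give the 1,1-dimethylallyl group.

Step 5
Reactants: 6 1-bromo-5-fluoro-4-(methoxymethoxy)-2-(2-methylbut-3-en-2-yl)benzene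
Product: 8 2-bromo-6-fluoro-5-(methoxymethoxy)-3-(2-methylbut-3-en-2-yl)benzaldehyde, via aryllithium 7 (not isolated)
Conditions: LiN(i-Pr)2, THF, −78 °C; then DMF; aqueous work-up
Reagents that add atoms: N,N-dimethylformamide, CN(C)C=O
Why: directed ortho-metalation at the most acidic ring C–H, the one flanked by Br and F, followed by formylation should place the CHO on C2' between the two halogens.

Step 6
Reactants: 8 2-bromo-6-fluoro-5-(methoxymethoxy)-3-(2-methylbut-3-en-2-yl)benzaldehyde, 9 2,2-dimethyloxirane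
Product: 12 5-bromo-8-(methoxymethoxy)-2,2-dimethyl-6-(2-methylbut-3-en-2-yl)-3,4-dihydro-2H-chromen-4-ol (racemic), via dilithio alkoxide 10 (not isolated), via dilithium diolate 11 (not isolated)
Conditions: 9, lithium 4,4'-di-tert-butylbiphenylide (2 equiv), THF, −78 °C; then 8, −78 to 0 °C; then KOt-Bu, DMPU, 80 °C; aqueous work-up
Reagents that add atoms: none
Why: Two-electron reductive opening of the strained oxirane 9 at its less substituted C–O bond should give the β-lithio alkoxide 10, a C–C–O 1,3-dinucleophile whose carbanion adds to the formyl carbon of 8 (new C3–C4 bond of the pyran) faster than it exchanges with the aryl bromide at −78 °C. The tertiary alkoxide of 11 should then close the six-membered ring by addition–elimination at the fluorine-bearing C3' (new O–C8a bond; 6-exo-trig attack on the C3'=C4' π bond through a Meisenheimer-type transition state with fluoride as leaving group), helped by the gem-dimethyl group and by the potassium counter-ion in a dipolar solvent. The closest known reaction types are the addition of β-lithio alkoxides from reductively opened epoxides to aldehydes (1,3-diol synthesis) and the intramolecular nucleophilic aromatic substitution of alkoxides on ortho-fluoroarenes to give chromans, run here in one flask as a formal [3+3] annulation. The only new stereocentre, the carbinol C4, is not controlled (racemic) and is removed in step 7. Site selectivity is needed between C3'–F and C1'–Br, both ortho to the side chain: fluoride is the better leaving group for addition–elimination and C1' is screened by the quaternary carbon on C6', while neither halogen has an ortho hydrogen, so no aryne can form. The secondary alkoxide cannot compete because it could only close a four-membered ring.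

Step 7
Reactants: 12 5-bromo-8-(methoxymethoxy)-2,2-dimethyl-6-(2-methylbut-3-en-2-yl)-3,4-dihydro-2H-chromen-4-ol
Product: 13 5-bromo-8-(methoxymethoxy)-2,2-dimethyl-6-(2-methylbut-3-en-2-yl)-2H-chromene
Conditions: Burgess reagent, toluene, 60 °C
Reagents that add atoms: none
Why: Burgess dehydration (syn-elimination of the benzylic sulfamate ester) can only form the C3=C4 bond, which should give the ring-locked cis alkene of the 2H-chromene and erase the carbinol stereocentre without acid that would endanger the MOM ether.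

Step 8
Reactants: 13 5-bromo-8-(methoxymethoxy)-2,2-dimethyl-6-(2-methylbut-3-en-2-yl)-2H-chromene
Product: 15 8-(methoxymethoxy)-2,2-dimethyl-6-(2-methylbut-3-en-2-yl)-2H-chromene-5-carbaldehyde, via aryllithium 14 (not isolated)
Conditions: t-BuLi (2 equiv), THF, −78 °C; then DMF; aqueous work-up
Reagents that add atoms: N,N-dimethylformamide, CN(C)C=O
Why: bromine–lithium exchange is insensitive to the two ortho substituents, and formylation of the aryllithium should give the C1' aldehyde.

Step 9
Reactants: 15 8-(methoxymethoxy)-2,2-dimethyl-6-(2-methylbut-3-en-2-yl)-2H-chromene-5-carbaldehyde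
Product: 16 5-ethynyl-8-(methoxymethoxy)-2,2-dimethyl-6-(2-methylbut-3-en-2-yl)-2H-chromene
Conditions: dimethyl (1-diazo-2-oxopropyl)phosphonate, K2CO3, MeOH, rt
Reagents that add atoms: dimethyl (1-diazo-2-oxopropyl)phosphonate, CC(=O)C(=[N+]=[N-])P(=O)(OC)OC
Why: Seyferth–Gilbert homologation in its Ohira–Bestmann form should turn the aldehyde into the terminal alkyne under mild basic conditions that leave the chromene and the MOM ether intact.

Step 10
Reactants: 17 2,4,6-trihydroxybenzaldehyde
Product: 18 2,4,6-trihydroxy-3-(3-methylbut-2-en-1-yl)benzaldehyde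
Conditions: 1-bromo-3-methylbut-2-ene, DBU, THF, 0 °C to rt
Reagents that add atoms: 1-bromo-3-methylbut-2-ene, CC(C)=CCBr
Why: C-alkylation of the phloroglucinol-type phenoxide, a vinylogous enolate with only one kind of free ring carbon, should install the prenyl group (C-prenylation).

Step 11
Reactants: 18 2,4,6-trihydroxy-3-(3-methylbut-2-en-1-yl)benzaldehyde
Product: 19 2-hydroxy-4,6-bis(methoxymethoxy)-3-(3-methylbut-2-en-1-yl)benzaldehyde
Conditions: MOMCl (2.2 equiv), i-Pr2NEt, CH2Cl2, 0 °C
Reagents that add atoms: chloromethyl methyl ether (MOMCl), COCCl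
Why: acetal ether formation should take the para OH and the less hindered ortho OH and leave free the hydrogen-bonded OH between CHO and prenyl, which is the one that must close ring C to give the 8-prenyl pattern.

Step 12
Reactants: 16 5-ethynyl-8-(methoxymethoxy)-2,2-dimethyl-6-(2-methylbut-3-en-2-yl)-2H-chromene, 19 2-hydroxy-4,6-bis(methoxymethoxy)-3-(3-methylbut-2-en-1-yl)benzaldehyde
Product: 22 1-[2-hydroxy-4,6-bis(methoxymethoxy)-3-(3-methylbut-2-en-1-yl)phenyl]-3-[8-(methoxymethoxy)-2,2-dimethyl-6-(2-methylbut-3-en-2-yl)-2H-chromen-5-yl]prop-2-yn-1-ol (racemic), via lithium acetylide 20 (not isolated), via sodium phenoxide 21 (not isolated)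
Conditions: 16, n-BuLi, THF, −78 °C; 19, NaH, THF, 0 °C; combine, −78 °C to rt; aqueous work-up
Reagents that add atoms: none
Why: 1,2-addition of the lithium acetylide to the aldehyde (alkynylation) should join the fragments through a rod-like alkyne that avoids the crowding at C1', and the new carbinol centre forms racemic and is oxidised away in step 13.

Step 13
Reactants: 22 1-[2-hydroxy-4,6-bis(methoxymethoxy)-3-(3-methylbut-2-en-1-yl)phenyl]-3-[8-(methoxymethoxy)-2,2-dimethyl-6-(2-methylbut-3-en-2-yl)-2H-chromen-5-yl]prop-2-yn-1-ol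
Product: 24 5,7-bis(methoxymethoxy)-2-[8-(methoxymethoxy)-2,2-dimethyl-6-(2-methylbut-3-en-2-yl)-2H-chromen-5-yl]-8-(3-methylbut-2-en-1-yl)-4H-chromen-4-one, via ynone 23 (not isolated)
Conditions: MnO2, CH2Cl2, rt; filter; then DMAP (cat.), DMF, 40 °C
Reagents that add atoms: none
Why: MnO2 oxidation of the benzylic propargylic alcohol should give the 2'-hydroxyaryl ynone, and amine-catalysed intramolecular oxa-Michael addition (6-endo-dig) of the free phenol at the β-alkyne carbon should close pyranone ring C.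

Step 14
Reactants: 24 5,7-bis(methoxymethoxy)-2-[8-(methoxymethoxy)-2,2-dimethyl-6-(2-methylbut-3-en-2-yl)-2H-chromen-5-yl]-8-(3-methylbut-2-en-1-yl)-4H-chromen-4-one
Product: 27 3-hydroxy-5,7-bis(methoxymethoxy)-2-[8-(methoxymethoxy)-2,2-dimethyl-6-(2-methylbut-3-en-2-yl)-2H-chromen-5-yl]-8-(3-methylbut-2-en-1-yl)-4H-chromen-4-one, via 3-lithioflavone 25 (not isolated), via boronate 26 (not isolated)
Conditions: LiN(i-Pr)2, THF, −78 °C; B(OMe)3; then AcOH, H2O2, 0 °C
Reagents that add atoms: hydrogen peroxide, OO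
Why: lithiation–borylation–oxidation at C3, the sp2 C–H next to the chromone carbonyl, should place the hydroxyl there by oxidation of a C–B bond, which does not touch the three electron-rich alkenes.

Step 15
Reactants: 27 3-hydroxy-5,7-bis(methoxymethoxy)-2-[8-(methoxymethoxy)-2,2-dimethyl-6-(2-methylbut-3-en-2-yl)-2H-chromen-5-yl]-8-(3-methylbut-2-en-1-yl)-4H-chromen-4-one
Product: 28 3,5,7-trihydroxy-2-[8-hydroxy-2,2-dimethyl-6-(2-methylbut-3-en-2-yl)-2H-chromen-5-yl]-8-(3-methylbut-2-en-1-yl)-4H-chromen-4-one (CNP0241222.0)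
Conditions: HCl (3 M aq., cat.), MeOH, 40 °C
Reagents that add atoms: none
Why: acid-catalysed acetal exchange (MOM ether methanolysis) should free the three phenols under conditions mild enough for the prenyl, 1,1-dimethylallyl and chromene units.

**Compound list**

1 | 5-bromo-2-fluorophenol | Oc1cc(Br)ccc1F | starting material
2 | 4-bromo-1-fluoro-2-(methoxymethoxy)benzene | COCOc1cc(Br)ccc1F | intermediate
3 | methyl 2-[4-fluoro-3-(methoxymethoxy)phenyl]-2-methylpropanoate | COCOc1cc(C(C)(C)C(=O)OC)ccc1F | intermediate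
4 | methyl 2-[2-bromo-4-fluoro-5-(methoxymethoxy)phenyl]-2-methylpropanoate | COCOc1cc(C(C)(C)C(=O)OC)c(Br)cc1F | intermediate
5 | 2-[2-bromo-4-fluoro-5-(methoxymethoxy)phenyl]-2-methylpropanal | COCOc1cc(C(C)(C)C=O)c(Br)cc1F | intermediate (not isolated)
6 | 1-bromo-5-fluoro-4-(methoxymethoxy)-2-(2-methylbut-3-en-2-yl)benzene | COCOc1cc(C(C)(C)C=C)c(Br)cc1F | intermediate
7 | [2-bromo-6-fluoro-5-(methoxymethoxy)-3-(2-methylbut-3-en-2-yl)phenyl]lithium | COCOc1cc(C(C)(C)C=C)c(Br)c([Li])c1F | intermediate (not isolated)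
8 | 2-bromo-6-fluoro-5-(methoxymethoxy)-3-(2-methylbut-3-en-2-yl)benzaldehyde | COCOc1cc(C(C)(C)C=C)c(Br)c(C=O)c1F | intermediate
9 | 2,2-dimethyloxirane | CC1(C)CO1 | starting material
10 | lithium 1-lithio-2-methylpropan-2-olate | [Li]CC(C)(C)O[Li] | intermediate (not isolated)
11 | dilithium 1-[2-bromo-6-fluoro-5-(methoxymethoxy)-3-(2-methylbut-3-en-2-yl)phenyl]-3-methylbutane-1,3-bis(olate) (racemic) | COCOc1cc(C(C)(C)C=C)c(Br)c(C(O[Li])CC(C)(C)O[Li])c1F | intermediate (not isolated)
12 | 5-bromo-8-(methoxymethoxy)-2,2-dimethyl-6-(2-methylbut-3-en-2-yl)-3,4-dihydro-2H-chromen-4-ol (racemic) | COCOc1cc(C(C)(C)C=C)c(Br)c2C(O)CC(C)(C)Oc12 | intermediate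
13 | 5-bromo-8-(methoxymethoxy)-2,2-dimethyl-6-(2-methylbut-3-en-2-yl)-2H-chromene | COCOc1cc(C(C)(C)C=C)c(Br)c2C=CC(C)(C)Oc12 | intermediate
14 | [8-(methoxymethoxy)-2,2-dimethyl-6-(2-methylbut-3-en-2-yl)-2H-chromen-5-yl]lithium | COCOc1cc(C(C)(C)C=C)c([Li])c2C=CC(C)(C)Oc12 | intermediate (not isolated)
15 | 8-(methoxymethoxy)-2,2-dimethyl-6-(2-methylbut-3-en-2-yl)-2H-chromene-5-carbaldehyde | COCOc1cc(C(C)(C)C=C)c(C=O)c2C=CC(C)(C)Oc12 | intermediate
16 | 5-ethynyl-8-(methoxymethoxy)-2,2-dimethyl-6-(2-methylbut-3-en-2-yl)-2H-chromene | COCOc1cc(C(C)(C)C=C)c(C#C)c2C=CC(C)(C)Oc12 | intermediate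
17 | 2,4,6-trihydroxybenzaldehyde | O=Cc1c(O)cc(O)cc1O | starting material
18 | 2,4,6-trihydroxy-3-(3-methylbut-2-en-1-yl)benzaldehyde | CC(C)=CCc1c(O)cc(O)c(C=O)c1O | intermediate
19 | 2-hydroxy-4,6-bis(methoxymethoxy)-3-(3-methylbut-2-en-1-yl)benzaldehyde | CC(C)=CCc1c(OCOC)cc(OCOC)c(C=O)c1O | intermediate
20 | lithium acetylide of 16 | COCOc1cc(C(C)(C)C=C)c(C#C[Li])c2C=CC(C)(C)Oc12 | intermediate (not isolated)
21 | sodium phenoxide of 19 | CC(C)=CCc1c(OCOC)cc(OCOC)c(C=O)c1O[Na] | intermediate (not isolated)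
22 | 1-[2-hydroxy-4,6-bis(methoxymethoxy)-3-(3-methylbut-2-en-1-yl)phenyl]-3-[8-(methoxymethoxy)-2,2-dimethyl-6-(2-methylbut-3-en-2-yl)-2H-chromen-5-yl]prop-2-yn-1-ol (racemic) | COCOc1cc(C(C)(C)C=C)c(C#CC(O)c3c(O)c(CC=C(C)C)c(OCOC)cc3OCOC)c2C=CC(C)(C)Oc12 | intermediate
23 | 1-[2-hydroxy-4,6-bis(methoxymethoxy)-3-(3-methylbut-2-en-1-yl)phenyl]-3-[8-(methoxymethoxy)-2,2-dimethyl-6-(2-methylbut-3-en-2-yl)-2H-chromen-5-yl]prop-2-yn-1-one | COCOc1cc(C(C)(C)C=C)c(C#CC(=O)c3c(O)c(CC=C(C)C)c(OCOC)cc3OCOC)c2C=CC(C)(C)Oc12 | intermediate (not isolated)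
24 | 5,7-bis(methoxymethoxy)-2-[8-(methoxymethoxy)-2,2-dimethyl-6-(2-methylbut-3-en-2-yl)-2H-chromen-5-yl]-8-(3-methylbut-2-en-1-yl)-4H-chromen-4-one | COCOc1cc(C(C)(C)C=C)c(-c3cc(=O)c4c(OCOC)cc(OCOC)c(CC=C(C)C)c4o3)c2C=CC(C)(C)Oc12 | intermediate
25 | 3-lithio derivative of 24 | COCOc1cc(C(C)(C)C=C)c(-c3c([Li])c(=O)c4c(OCOC)cc(OCOC)c(CC=C(C)C)c4o3)c2C=CC(C)(C)Oc12 | intermediate (not isolated)
26 | dimethyl boronate of 24 at C3 | COCOc1cc(C(C)(C)C=C)c(-c3c(B(OC)OC)c(=O)c4c(OCOC)cc(OCOC)c(CC=C(C)C)c4o3)c2C=CC(C)(C)Oc12 | intermediate (not isolated)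
27 | 3-hydroxy-5,7-bis(methoxymethoxy)-2-[8-(methoxymethoxy)-2,2-dimethyl-6-(2-methylbut-3-en-2-yl)-2H-chromen-5-yl]-8-(3-methylbut-2-en-1-yl)-4H-chromen-4-one | COCOc1cc(C(C)(C)C=C)c(-c3c(O)c(=O)c4c(OCOC)cc(OCOC)c(CC=C(C)C)c4o3)c2C=CC(C)(C)Oc12 | intermediate
28 | 3,5,7-trihydroxy-2-[8-hydroxy-2,2-dimethyl-6-(2-methylbut-3-en-2-yl)-2H-chromen-5-yl]-8-(3-methylbut-2-en-1-yl)-4H-chromen-4-one | C=CC(C)(C)c1cc(O)c2c(c1-c1oc3c(CC=C(C)C)c(O)cc(O)c3c(=O)c1O)C=CC(C)(C)O2 | target

**Count and risks**

Total step count: 15. Longest linear sequence: 13 steps (steps 1–9 and 12–15); steps 10–11 make the ring-A fragment.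

Steps most likely to fail:

1. Step 6. The ring closure may stall at the open diol, because the aryl fluoride carries no activating group once the formyl carbon has been attacked; electron-transfer loss of bromine under the hot basic conditions is a second risk. The fallback sets out from 8 and comes back at 13. The fluoride of 8, still activated by the ortho formyl group, is displaced by the potassium alkoxide of 2-methylbut-3-en-2-ol (KH, THF) to give 2-bromo-5-(methoxymethoxy)-3-(2-methylbut-3-en-2-yl)-6-[(2-methylbut-3-en-2-yl)oxy]benzaldehyde F1. Wittig methylenation gives 1-bromo-2-ethenyl-4-(methoxymethoxy)-6-(2-methylbut-3-en-2-yl)-3-[(2-methylbut-3-en-2-yl)oxy]benzene F2. Ring-closing olefin metathesis with the second-generation Grubbs catalyst then forms the C3=C4 bond and returns to 13, so that 12 and step 7 are bypassed.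

2. Step 14. Deprotonation may be unselective (ring-A C6–H between two MOM ethers, benzylic prenyl CH2), boron trapping may be incomplete, or the peroxide may attack the prenyl or chromene alkenes. The fallback sets out from 15 and comes back at 27. Commercial 2,4,6-trihydroxyacetophenone is C-prenylated (1-bromo-3-methylbut-2-ene, DBU) to 1-[2,4,6-trihydroxy-3-(3-methylbut-2-en-1-yl)phenyl]ethan-1-one F3 and protected (MOMCl, i-Pr2NEt) to 1-[2-hydroxy-4,6-bis(methoxymethoxy)-3-(3-methylbut-2-en-1-yl)phenyl]ethan-1-one F4. Claisen–Schmidt condensation of F4 with aldehyde 15 (KOH, EtOH) gives (2E)-1-[2-hydroxy-4,6-bis(methoxymethoxy)-3-(3-methylbut-2-en-1-yl)phenyl]-3-[8-(methoxymethoxy)-2,2-dimethyl-6-(2-methylbut-3-en-2-yl)-2H-chromen-5-yl]prop-2-en-1-one F5. Algar–Flynn–Oyamada oxidative cyclisation (H2O2, NaOH, MeOH) then delivers the C3 oxygen during closure of ring C and gives 27.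

3. Step 9. Addition of the diazophosphonate anion to the carbonyl, which is shielded by the quaternary carbon on one side and the pyran CH on the other, may be slow, so that the aldehyde is recovered or degraded by methoxide. The fallback sets out from 13 and comes back at 16. The aryllithium 14 (t-BuLi, THF, −78 °C) is alkynylated directly by addition–elimination on triisopropyl[(4-methylbenzenesulfonyl)ethynyl]silane to give triisopropyl{[8-(methoxymethoxy)-2,2-dimethyl-6-(2-methylbut-3-en-2-yl)-2H-chromen-5-yl]ethynyl}silane F6, and Bu4NF in THF removes the silyl group to give 16.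

Further compounds
F1 | step 6 | 2-bromo-5-(methoxymethoxy)-3-(2-methylbut-3-en-2-yl)-6-[(2-methylbut-3-en-2-yl)oxy]benzaldehyde | COCOc1cc(C(C)(C)C=C)c(Br)c(C=O)c1OC(C)(C)C=C
F2 | step 6 | 1-bromo-2-ethenyl-4-(methoxymethoxy)-6-(2-methylbut-3-en-2-yl)-3-[(2-methylbut-3-en-2-yl)oxy]benzene | COCOc1cc(C(C)(C)C=C)c(Br)c(C=C)c1OC(C)(C)C=C
F3 | step 14 | 1-[2,4,6-trihydroxy-3-(3-methylbut-2-en-1-yl)phenyl]ethan-1-one | CC(=O)c1c(O)cc(O)c(CC=C(C)C)c1O
F4 | step 14 | 1-[2-hydroxy-4,6-bis(methoxymethoxy)-3-(3-methylbut-2-en-1-yl)phenyl]ethan-1-one | CC(=O)c1c(OCOC)cc(OCOC)c(CC=C(C)C)c1O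
F5 | step 14 | (2E)-1-[2-hydroxy-4,6-bis(methoxymethoxy)-3-(3-methylbut-2-en-1-yl)phenyl]-3-[8-(methoxymethoxy)-2,2-dimethyl-6-(2-methylbut-3-en-2-yl)-2H-chromen-5-yl]prop-2-en-1-one | COCOc1cc(C(C)(C)C=C)c(/C=C/C(=O)c3c(O)c(CC=C(C)C)c(OCOC)cc3OCOC)c2C=CC(C)(C)Oc12
F6 | step 9 | triisopropyl{[8-(methoxymethoxy)-2,2-dimethyl-6-(2-methylbut-3-en-2-yl)-2H-chromen-5-yl]ethynyl}silane | COCOc1cc(C(C)(C)C=C)c(C#C[Si](C(C)C)(C(C)C)C(C)C)c2C=CC(C)(C)Oc12
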